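Both C3–aryl bonds are disconnected at once by a double retro 1,2-aryl shift. C3–C1′ (7-hydroxychromone half, ring B′) and C3″–C1‴ (8-chloro-5,7-dihydroxychromone half, ring B‴) are traced back to Cβ–aryl bonds of a diaryl-ether-bridged bis(2′-hydroxychalcone). One thallium(III) operation, a copy of the isoflavone-synthase migration, moves both rings from Cβ to Cα. It exploits the oxygen para to each migrating carbon: O4′ on B′ and the bridging oxygen on C4‴ of B‴. In the retrosynthetic direction C2 and C2″ become formyl carbons, so the unactivated C3′–O–C4‴ ether reduces to an SNAr on 4-fluorobenzaldehyde. Two ordered aldol condensations tell the halves apart. C8″–Cl is bought next to the only free phenol of ring A″.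

Key step: step 5

Remark on stereochemistry: the target has no stereocentre, no hindered axis and no C=C geometry. It is achiral, so no enantioselective step is needed.
Remark on supply: 2-chloro-3,5-dimethoxyphenol is taken to be a catalogue compound.
Remark on locants: unprimed and ′ refer to the 7-hydroxychromone half (rings A, C, B′). ″ and ‴ refer to the chlorinated half (rings A″, C″, B‴). In the open-chain compounds Cα is next to C=O and Cβ is the next carbon.

Step 1
Reactants: 1 2-chloro-3,5-dimethoxyphenol
Product: 2 1-(3-chloro-2-hydroxy-4,6-dimethoxyphenyl)ethan-1-one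
Conditions: Ac2O, BF3·OEt2 (as solvent), 85 °C; then H2O
Reagents that add atoms: acetic anhydride, CC(=O)OC(C)=O
Why: Friedel–Crafts acylation (O-acetylation/Fries manifold) should go to C6, the only free position ortho to the phenol, because only there is the product locked as a chelated o-hydroxyaryl ketone, whereas C4 lies between two methoxy groups and offers no chelate.

Step 2
Reactants: 3 isovanillin (3-hydroxy-4-methoxybenzaldehyde); 4 paeonol (1-(2-hydroxy-4-methoxyphenyl)ethan-1-one)
Product: 5 (E)-3-(3-hydroxy-4-methoxyphenyl)-1-(2-hydroxy-4-methoxyphenyl)prop-2-en-1-one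
Conditions: KOH (50% aq.), EtOH, rt; then aq. HCl
Reagents that add atoms: none
Why: Claisen–Schmidt condensation in which 4 is the only enolisable partner and 3 the only aldehyde (its phenoxide is meta to CHO and does not switch it off), and E1cB dehydration under thermodynamic control should give the (E)-enone.

Step 3
Reactants: 5 (E)-3-(3-hydroxy-4-methoxyphenyl)-1-(2-hydroxy-4-methoxyphenyl)prop-2-en-1-one; 6 4-fluorobenzaldehyde
Product: 7 4-{5-[(E)-3-(2-hydroxy-4-methoxyphenyl)-3-oxoprop-1-en-1-yl]-2-methoxyphenoxy}benzaldehyde
Conditions: K2CO3, DMF, 100 °C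
Reagents that add atoms: none
Why: SNAr in which the para-formyl group stabilises the Meisenheimer adduct and fluoride leaves, and the free 3-phenoxide of 5 should react ahead of the 2′-OH, which is held in a hydrogen bond to its carbonyl as in the selective alkylation of chelated o-hydroxyaryl ketones.

Step 4
Reactants: 7 4-{5-[(E)-3-(2-hydroxy-4-methoxyphenyl)-3-oxoprop-1-en-1-yl]-2-methoxyphenoxy}benzaldehyde; 2 1-(3-chloro-2-hydroxy-4,6-dimethoxyphenyl)ethan-1-one
Product: 8 bis-chalcone, (E)-1-(3-chloro-2-hydroxy-4,6-dimethoxyphenyl)-3-(4-{5-[(E)-3-(2-hydroxy-4-methoxyphenyl)-3-oxoprop-1-en-1-yl]-2-methoxyphenoxy}phenyl)prop-2-en-1-one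
Conditions: KOH (50% aq.), EtOH–THF, rt; then aq. HCl
Reagents that add atoms: none
Why: second Claisen–Schmidt condensation with 2 as the only enolisable ketone and 7 as the only aldehyde, the first enone being shielded from Michael addition as its electron-rich 2′-phenoxide, and E1cB dehydration should again give the (E)-alkene.

Step 5
Reactants: 8 bis-chalcone
Product: 9 bis-acetal, 1-(3-chloro-2-hydroxy-4,6-dimethoxyphenyl)-2-(4-{5-[1-(2-hydroxy-4-methoxyphenyl)-3,3-dimethoxy-1-oxopropan-2-yl]-2-methoxyphenoxy}phenyl)-3,3-dimethoxypropan-1-one (mixture of Cα epimers)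
Conditions: Tl(NO3)3·3H2O (2.4 equiv), MeOH–CH2Cl2, rt
Reagents that add atoms: methanol, CO
Why: Thallium(III) adds as an electrophile to each enone C=C, with thallium ending on Cα and methanol entering at Cβ, the benzylic carbon whose cation is stabilised by the oxygen para to it (O4′ in ring B′, the bridging oxygen on C4‴ in ring B‴). Heterolysis of the weak C–Tl bond (Tl(III) to Tl(I)) is assisted by the aryl ring, which bridges as a phenonium ion and moves from Cβ to Cα, so that C3–C1′ and C3″–C1‴ of the target are formed without any coupling handle, although each bond joins two donor-type carbons; the methoxy-stabilised cation left at Cβ takes up a second methanol and becomes the acetal carbon, the future C2/C2″. The closest known reaction type is the thallium(III) nitrate oxidative rearrangement of 2′-hydroxychalcones to 1,2-diaryl-3,3-dimethoxypropan-1-ones, the chemical counterpart of the isoflavone-synthase aryl migration, run here on the two enones of one molecule. No ring is closed, and the two new stereocentres (Cα, Cα″) arise without control, which is harmless because both become sp2 in step 6. The step needs aryl migration to outrun attack of the 2′-oxygens on Cα and oxidation of the A rings: both migrating rings carry a para oxygen donor, both OH groups are tied to their carbonyls by hydrogen bonds, the OH of ring A″ is further weakened as a nucleophile by the ortho chlorine, and the oxidant is kept close to two equivalents.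

Step 6
Reactants: 9 bis-acetal
Product: 10 tetra-O-methyl ether of the target, 8-chloro-5,7-dimethoxy-3-{4-[2-methoxy-5-(7-methoxy-4-oxo-4H-chromen-3-yl)phenoxy]phenyl}-4H-chromen-4-one
Conditions: HCl (cat., 10% aq.), MeOH, reflux
Reagents that add atoms: none
Why: acid-catalysed acetal ionisation and cyclocondensation, in which each oxocarbenium carbon is attacked by the neighbouring phenol (six-membered closure, 6-exo-trig) and loss of the second methanol gives the 4-pyranone, both stereocentres vanish, and chlorine can only end at C8″ because the oxygen next to it is the only free OH of ring A″.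

Step 7
Reactants: 10 tetra-O-methyl ether of the target
Product: 11 Bisoflavolin L
Conditions: BBr3 (excess), CH2Cl2, −78 °C to rt; then H2O
Reagents that add atoms: none
Why: Lewis-acid ether cleavage in which BBr3 binds each methoxy oxygen and bromide removes the methyl group by SN2, while the diaryl ether, the aryl chloride and the pyranones offer no sp3 C–O bond and should persist.

Compound list
1 | 2-chloro-3,5-dimethoxyphenol | Oc1cc(OC)cc(OC)c1Cl | starting material
2 | 1-(3-chloro-2-hydroxy-4,6-dimethoxyphenyl)ethan-1-one | CC(=O)c1c(O)c(Cl)c(OC)cc1OC | intermediate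
3 | isovanillin (3-hydroxy-4-methoxybenzaldehyde) | COc1ccc(C=O)cc1O | starting material
4 | paeonol (1-(2-hydroxy-4-methoxyphenyl)ethan-1-one) | CC(=O)c1ccc(OC)cc1O | starting material
5 | (E)-3-(3-hydroxy-4-methoxyphenyl)-1-(2-hydroxy-4-methoxyphenyl)prop-2-en-1-one | COc1ccc(C(=O)/C=C/c2ccc(OC)c(O)c2)c(O)c1 | intermediate
6 | 4-fluorobenzaldehyde | O=Cc1ccc(F)cc1 | starting material
7 | 4-{5-[(E)-3-(2-hydroxy-4-methoxyphenyl)-3-oxoprop-1-en-1-yl]-2-methoxyphenoxy}benzaldehyde | COc1ccc(C(=O)/C=C/c2ccc(OC)c(Oc3ccc(C=O)cc3)c2)c(O)c1 | intermediate
8 | diaryl-ether-bridged (E,E)-bis(2′-hydroxychalcone) | COc1ccc(C(=O)/C=C/c2ccc(OC)c(Oc3ccc(/C=C/C(=O)c4c(O)c(Cl)c(OC)cc4OC)cc3)c2)c(O)c1 | intermediate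
9 | bis(dimethyl acetal) after the double aryl shift (both Cα centres uncontrolled, mixture of racemic diastereomers) | COc1ccc(C(=O)C(C(OC)OC)c2ccc(OC)c(Oc3ccc(C(C(OC)OC)C(=O)c4c(O)c(Cl)c(OC)cc4OC)cc3)c2)c(O)c1 | intermediate
10 | tetra-O-methyl ether of Bisoflavolin L | O=c1c(-c2ccc(OC)c(Oc3ccc(-c4coc5c(Cl)c(OC)cc(OC)c5c4=O)cc3)c2)coc2cc(OC)ccc12 | intermediate
11 | Bisoflavolin L | O=c1c(-c2ccc(O)c(Oc3ccc(-c4coc5c(Cl)c(O)cc(O)c5c4=O)cc3)c2)coc2cc(O)ccc12 | target

Total step count: 7.
Longest linear sequence: 6 steps (3 → 5 → 7 → 8 → 9 → 10 → 11).

Steps most likely to fail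

Step 5. In the half whose para donor is only an aryloxy group (ring B‴), the aryl shift may lose against closure of a five-membered ring by the 2′-oxygen at Cα or against plain solvent capture. The second oxidation may also stall or run on into the enolisable product. The fallback sets out from 8 and comes back at 10. It changes the migrating group and takes the oxidant out of the rearrangement.
- Both 2′-OH groups are capped (NaH, MOMCl, DMF, 0 °C) to give the bis(methoxymethyl) ether F1.
- Weitz–Scheffer epoxidation (H2O2, NaOH, MeOH–acetone) should give the bis(trans-epoxide) F2.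
- Brief treatment with BF3·OEt2 in CH2Cl2 at 0 °C opens each epoxide at the benzylic Cβ. It triggers a Meinwald-type 1,2-aroyl shift from Cα to Cβ and gives the bis(α-formyl ketone) F3. In F3 the old formyl carbon is now the future C3.
- HCl in refluxing MeOH then removes both methoxymethyl groups and cyclodehydrates to 10.

Step 3. At 100 °C with carbonate, several processes could erode the reaction. They are arylation of the chelated 2′-oxygen, base-induced closure of the enone to the chromanone, and condensation of the chromanone's α-CH2 with an aldehyde. The fallback sets out from 5 and comes back at 7. The ether is made by a Chan–Lam coupling, with the aryl group brought in as a nucleophile and joined oxidatively at room temperature under a weak base (4-formylphenylboronic acid, Cu(OAc)2, pyridine, 4 Å molecular sieves, CH2Cl2, air). This way makes no compound outside the list (F0).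

Step 7. Cleavage may stall at the two 7-type methyl ethers, whose oxygens are the least basic. Under forcing acidic conditions ring C″ may also open and reclose on the other ortho oxygen, a Wessely–Moser-type process that would move chlorine from C8″ to C6″. The fallback sets out from 10 and comes back at 11. It splits the end-game into two stages with complementary mechanisms.
- BBr3 at −78 to 0 °C removes only the chelation-assisted 5″-methyl and the ordinary 4′-methyl. This gives the 7,7″-di-O-methyl ether F4.
- The remaining methyl groups sit on the best phenoxide leaving groups, para to C4=O and C4″=O. They are taken off under non-acidic conditions by SN2 attack of a thiolate (NaSEt, DMF, 110 °C; then aq. HCl).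

Further compounds
F1 | step 5 | bis(methoxymethyl) ether of 8 (both 2′-oxygens as OCH2OCH3) | COc1ccc(C(=O)/C=C/c2ccc(OC)c(Oc3ccc(/C=C/C(=O)c4c(OCOC)c(Cl)c(OC)cc4OC)cc3)c2)c(OCOC)c1
F2 | step 5 | bis(trans-epoxide) of F1 (both racemic trans,trans diastereomers expected, one drawn) | COc1ccc(C(=O)[C@H]2O[C@@H]2c3ccc(OC)c(Oc4ccc([C@H]5O[C@@H]5C(=O)c6c(OCOC)c(Cl)c(OC)cc6OC)cc4)c3)c(OCOC)c1
F3 | step 5 | bis(α-formyl ketone), bis(2-aryl-3-oxopropanal) (both Cα centres configurationally labile) | COc1ccc(C(=O)C(C=O)c2ccc(OC)c(Oc3ccc(C(C=O)C(=O)c4c(OCOC)c(Cl)c(OC)cc4OC)cc3)c2)c(OCOC)c1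
F0 | step 3 | none | none
F4 | step 7 | 7,7″-di-O-methyl ether of 11 | O=c1c(-c2ccc(O)c(Oc3ccc(-c4coc5c(Cl)c(OC)cc(O)c5c4=O)cc3)c2)coc2cc(OC)ccc12
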